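The earlier runs and the new flask stem from a simulated flask on assumed constants, noise included.

**Stirred vessel.** Reagent and free catalyst stand in the vessel, and substrate runs in at a steady rate. The new flasks differ in dosing time, and the earlier runs, elm and larch, carry more reagent.

| flask | substrate | reagent | free catalyst | remark | time |
|---|---|---|---|---|---|
| elm | 0.29 M (fed, over 8.0 s) | 0.61 M | 0.75 mM | run made earlier; the fed solution adds 0.25 times the starting volume |  |
| larch | 0.29 M (fed, over 8.0 s) | 0.96 M | 0.75 mM | run made earlier; the fed solution adds 0.25 times the starting volume |  |
| Monday's | 0.29 M (fed, over 8.0 s) | 0.435 M | 0.75 mM | the fed solution adds 0.25 times the starting volume | 5.0 min |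
| Saturday's | 0.29 M (fed, over 12 s) | 0.435 M | 0.75 mM | the fed solution adds 0.25 times the starting volume | 5.0 min |
| Friday's | 0.29 M (fed, over 20 s) | 0.435 M | 0.75 mM | the fed solution adds 0.25 times the starting volume | 5.0 min |
| Thursday's | 0.29 M (fed, over 25 s) | 0.435 M | 0.75 mM | the fed solution adds 0.25 times the starting volume | 5.0 min |

| run | time / min | target / % | substrate / % |
|---|---|---|---|
| elm | 1.50 | 58 | 1 |
| elm | 3.00 | 79 | 1 |
| elm | 5.00 | 91 | 0 |
| elm | 6.00 | 93 | 2 |
| larch | 0.833 | 52 | 2 |
| larch | 2.00 | 83 | 0 |
| larch | 4.00 | 97 | 0 |
| larch | 6.00 | 99 | 1 |

(each reading ± 1.5 percentage points)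

- charges are per starting volume, the dose included; the dosed solution carries all of it
- steps thought possible: substrate + free catalyst -> spent catalyst; reagent + free catalyst + intermediate -> free catalyst + target; substrate + free catalyst -> free catalyst + intermediate
- "hardly changes" means that all values lie within two and a half points (for a concentration: within two and a half percent of the largest)

- amount of target at the end, in percent of the substrate charged for Monday's, Saturday's, Friday's, Thursday's, in this order
- the course of these numbers from the first flask to the last (rises, then falls / rises all the way / hardly changes / falls all the way / falls, then rises)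

**Main step.** Take substrate as turned into intermediate at once: in elm and larch it reads 1% and 2% at the first reading, while target takes minutes. Then write the balance of substrate, charged in the smaller amount (the limiting reagent). With charges S of substrate and R of reagent, and x the share of S that has become target, intermediate is S(1 − x) and reagent is R − Sx. If the rate is the product of these two times a constant κ, then ln[(R − Sx)/(R(1 − x))] = κ(R − S)t.

Count t from the middle of the dose. Elm at 3.00 min gives 1.16 M⁻¹ min⁻¹, and larch at 2.00 min gives 1.15 M⁻¹ min⁻¹. Take their mean, 1.15 M⁻¹ min⁻¹, as κ, the working constant of target formation at this catalyst charge. With the whole charge in at time zero, Monday's reaches 79.7% at 5.0 min.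

**Add the dose.** Substrate arrives over the dosing time, so take half of that time off the clock. My row becomes 79.4%, 79.2%, 78.9%, 78.7%, a fall of 0.70 percentage points from Monday's to Thursday's.

**Add the rest.** Dilution and catalyst loss remain. Elm has the same catalyst charge and the same feed volume as the new flasks. Both substrate steps are first order in substrate and free catalyst, so the loss per substrate consumed stays the same. Both effects therefore sit inside κ, and the row stands.

**The forecast.** It gives 79.3%, 79.1%, 78.8%, 78.6%, and says the row hardly changes, since “Longer feeds only lose half the feed time of reaction”. My Monday's value stands 0.100 points above its number.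

**The result.** The flasks end at 80.2%, 80.1%, 79.8%, 79.6% of the substrate charged, and the row hardly changes.

    substrate + free catalyst → spent catalyst (k = 0.100 M⁻¹ s⁻¹)
    reagent + free catalyst + intermediate → free catalyst + target (k = 45.0 M⁻² s⁻¹)
    substrate + free catalyst → free catalyst + intermediate (k = 560 M⁻¹ s⁻¹)

**Two clocks.** On Monday's at 0.109 min, the half-life of substrate by its step to intermediate is 2.1 s, far shorter than the 1.2 min of intermediate by its step to target, and at 5.00 min intermediate still holds 19.8% of the substrate charged. Put the end values through the balance: κ reads 1.19 M⁻¹ min⁻¹ on Monday's and 1.20 M⁻¹ min⁻¹ on Thursday's, against the 1.15 M⁻¹ min⁻¹ read off elm and larch.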